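Germacranolide numbering is used (ring C1–C10, acrylate C11–C13, C14 on C10, C15 on C4). The route rests on cutting the α-methylene-γ-butyrolactone off the ten-membered ring at O–C6 and C11–C7. Because C6 is allylic to the C4=C5 enal double bond, the lactone is the retron of a palladium-catalysed heteroannulation: 2-bromoacrylic acid adds across the C6=C7 end of a ring-embedded C4=C5–C6=C7 dienal, vinyl carbon to C7 and carboxylate oxygen to the allyl terminus C6, setting both lactone stereocentres and restoring the enal. The precursor is a ten-membered (4E,6E)-dienal carrying the C1–C10 epoxide and silyl ethers at O8 and O14, closed by an intramolecular Horner–Wadsworth–Emmons reaction.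

Key step: step 14

Remark: aldehyde 5 is taken as a catalogue compound (otherwise one oxidation from commercial 3-[(4-methoxybenzyl)oxy]propan-1-ol). TBSO = tert-butyldimethylsilyloxy.

Step 1
Reactants: 1 (S)-benzyl glycidyl ether; 2 triethyl phosphonoacetate
Product: 4 diethyl [(5S)-5-[(benzyloxy)methyl]-2-oxooxolan-3-yl]phosphonate (both C3 epimers), via ring-opened hydroxy ester 3 (not isolated)
Conditions: NaH, toluene, 0 °C then 100 °C; aq. NH4Cl
Reagents that add atoms: none
Why: The sodium phosphonoacetate carbanion opens the epoxide by SN2 attack at its unsubstituted CH2 (C9) and the alkoxide lactonises onto the ethyl ester, so C8 keeps the configuration of the glycidyl ether.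

Step 2
Reactants: 4 phosphono lactone; 5 3-[(4-methoxybenzyl)oxy]propanal
Product: 6 (3E,5S)-5-[(benzyloxy)methyl]-3-{3-[(4-methoxybenzyl)oxy]propylidene}oxolan-2-one
Conditions: NaH, THF, 0 °C → rt
Reagents that add atoms: none
Why: Horner–Wadsworth–Emmons olefination of the α-phosphono lactone should favour the E-alkylidene lactone (carbonyl trans to the chain), which fixes the later cis relationship of C2 and C9 on the epoxide; any Z isomer would be removed by chromatography.

Step 3
Reactants: 6 alkylidene lactone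
Product: 7 (2E,4S)-5-(benzyloxy)-2-{3-[(4-methoxybenzyl)oxy]propylidene}pentane-1,4-diol
Conditions: DIBAL-H (4.5 equiv), CH2Cl2, −78 → 0 °C; Rochelle salt
Reagents that add atoms: none
Why: Exhaustive 1,2-reduction of the α-alkylidene lactone with DIBAL-H should open it to the primary allylic alcohol (C14) and the secondary alcohol (C8) without changing the alkene geometry or C8.

Step 4
Reactants: 7 allylic diol
Product: 8 (2S)-1-(benzyloxy)-3-[(2R,3R)-2-(hydroxymethyl)-3-{2-[(4-methoxybenzyl)oxy]ethyl}oxiran-2-yl]propan-2-ol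
Conditions: Ti(OiPr)4 (0.2 equiv), D-(−)-diethyl tartrate (0.24 equiv), t-BuOOH, 4 Å MS, CH2Cl2, −20 °C
Reagents that add atoms: tert-butyl hydroperoxide CC(C)(C)OO
Why: Sharpless asymmetric epoxidation of the primary allylic alcohol (the homoallylic C8–OH does not direct) delivers oxygen under reagent control, D-(−)-tartrate giving the (1R,10R) epoxide.

Step 5
Reactants: 8 epoxy diol
Product: 9 bis-TBS ether of 8 (O8 and O14 silylated)
Conditions: TBSCl, imidazole, DMAP (cat.), DMF, rt → 35 °C
Reagents that add atoms: tert-butyldimethylsilyl chloride CC(C)(C)[Si](C)(C)Cl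
Why: Imidazole-mediated silylation protects both hydroxyls as base- and hydride-stable TBS ethers, which later also serve as the bulky, non-ionisable group at C8 in the key step.

Step 6
Reactants: 9 bis-TBS ether
Product: 10 2-[(2R,3R)-3-[(2S)-3-(benzyloxy)-2-(TBSO)propyl]-3-[(TBSO)methyl]oxiran-2-yl]ethan-1-ol
Conditions: DDQ, CH2Cl2/pH 7 buffer, 0 °C
Reagents that add atoms: none
Why: Oxidative cleavage of the electron-rich PMB ether with DDQ should leave the benzyl ether, the silyl ethers and, under buffered conditions, the epoxide intact.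

Step 7
Reactants: 10 primary alcohol
Product: 11 (2R,3R)-2-[(2S)-3-(benzyloxy)-2-(TBSO)propyl]-3-(2-iodoethyl)-2-[(TBSO)methyl]oxirane
Conditions: I2, PPh3, imidazole, CH2Cl2, 0 °C
Reagents that add atoms: iodine II
Why: Appel-type iodination converts the unhindered primary alcohol into the iodide under buffered, near-neutral conditions that a trisubstituted epoxide tolerates.

Step 8
Reactants: 11 iodide; 12 diethyl {2-[methoxy(methyl)amino]-2-oxoethyl}phosphonate
Product: 13 diethyl [(2RS)-4-{(2R,3R)-3-[(2S)-3-(benzyloxy)-2-(TBSO)propyl]-3-[(TBSO)methyl]oxiran-2-yl}-1-[methoxy(methyl)amino]-1-oxobutan-2-yl]phosphonate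
Conditions: NaH, DMF, 0 → 45 °C (12 in excess)
Reagents that add atoms: none
Why: SN2 alkylation of the stabilised phosphonoacetamide carbanion with the primary iodide forms C3–C4; the new centre at C4 is irrelevant because it becomes sp2 in step 12.

Step 9
Reactants: 13 benzyl ether
Product: 14 the corresponding primary alcohol (C7–OH)
Conditions: H2 (1 atm), 10% Pd/C, EtOAc, rt
Reagents that add atoms: none
Why: Hydrogenolysis removes the benzyl ether at a stage where the molecule has no alkene, and silyl ethers, epoxide and Weinreb amide are stable under neutral conditions.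

Step 10
Reactants: 14 primary alcohol
Product: 15 the corresponding α-silyloxy aldehyde (C7 aldehyde)
Conditions: Dess–Martin periodinane, pyridine, CH2Cl2, 0 °C → rt
Reagents that add atoms: none
Why: Dess–Martin oxidation gives the α-silyloxy aldehyde under buffered conditions that should not epimerise C8.

Step 11
Reactants: 15 aldehyde; 16 (triphenylphosphoranylidene)acetaldehyde
Product: 17 the E-enal (C5 aldehyde, C6=C7)
Conditions: toluene, 70 °C
Reagents that add atoms: none
Why: Wittig reaction with the stabilised formyl ylide should give the E-enal, and the un-ionised phosphonate is a spectator in the absence of base.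

Step 12
Reactants: 17 enal phosphonate
Product: 18 ten-membered (4E,6E)-dienyl Weinreb amide, (1R,8S,10R)
Conditions: slow addition of 17 to NaH, THF, 0 °C → rt, final concentration about 1 mM
Reagents that add atoms: none
Why: Intramolecular Horner–Wadsworth–Emmons olefination closes the ring at C4=C5, where the intrinsic preference of the reaction (amide trans to C6) and of the ring (C3 and C6 cis, a cis-cycloalkene) coincide.

Step 13
Reactants: 18 Weinreb amide
Product: 19 ten-membered (4E,6E)-dienal, (1R,8S,10R)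
Conditions: DIBAL-H (1.5 equiv), THF, −78 °C; aq. Rochelle salt
Reagents that add atoms: none
Why: DIBAL-H reduction of the Weinreb amide stops at the aldehyde through the chelated tetrahedral intermediate and should leave silyl ethers and epoxide untouched.

Step 14
Reactants: 19 dienal; 20 2-bromoacrylic acid
Product: 22 (1R,6R,7S,8S,10R,4E)-8,14-bis(TBSO)-1,10-epoxy-15-oxogermacra-4,11(13)-dien-12,6-olide, via allylpalladium carboxylate palladacycle 21 (not isolated)
Conditions: Pd(OAc)2 (10 mol %), PPh3 (20 mol %), Na2CO3, n-Bu4NCl, DMF, 60 °C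
Reagents that add atoms: none
Why: Pd(0) inserts into the C–Br bond of 2-bromoacrylate, the vinylpalladium adds syn across the less substituted C6=C7 bond with carbon going to the δ-carbon C7 of the dienal, and the resulting C4–C6 allyl/dienolate palladium, held as carboxylate palladacycle 21, forms the C6–O bond by reductive elimination on the palladium-bearing face, regenerating Pd(0) and the C4=C5 enal. The closest known reaction type is the Larock heteroannulation of 1,3-dienes by vinylic or aryl halides that carry an O–H, N–H or CO2H nucleophile. The γ-lactone closes as a five-membered ring by 1,2-annulation, the carboxylate attacking the allyl terminus next to the new C–C bond rather than C4 (seven-membered ring, loss of conjugation). C7 should be set by carbopalladation on the exposed peripheral face of the E-configured C6=C7 bond in the ring conformer that places the bulky C8–OTBS group pseudo-equatorial, and C6 by syn delivery of oxygen from palladium, so that net syn addition to an E-alkene gives the trans-fused lactone (H6/H7 anti), also the thermodynamically preferred isomer if the allylic ester re-ionises. The step needs site selectivity for C6=C7 over the hindered aldehyde-bearing C4=C5, regioselectivity for C7 and C–O closure ahead of β-hydride elimination; sterics and the 1,6-acceptor polarity of the dienal secure the first two, the stabilised allyl intermediate with its internal carboxylate the third, and the silyl ether at C8 cannot ionise to a competing allyl complex.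

Step 15
Reactants: 22 bis-TBS lactone
Product: 23 (1R,6R,7R,8S,10R,4E)-1,10-epoxy-8,14-dihydroxy-15-oxogermacra-4,11(13)-dien-12,6-olide
Conditions: HF·pyridine, pyridine, THF, 0 °C → rt
Reagents that add atoms: none
Why: Buffered fluoride desilylation frees the C8 and C14 hydroxyls under mildly acidic conditions chosen to avoid base-induced translactonisation to O8 and conjugate addition to the α-methylene lactone.

Step 16
Reactants: 23 diol
Product: 24 CNP0211286.1, (1R,6R,7R,8S,10R,4E)-8,14-diacetoxy-1,10-epoxy-15-oxogermacra-4,11(13)-dien-12,6-olide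
Conditions: Ac2O, pyridine, DMAP (cat.), CH2Cl2, 0 °C
Reagents that add atoms: acetic anhydride CC(=O)OC(C)=O
Why: Acylation of the secondary C8 and primary C14 alcohols gives the diacetate without touching any stereocentre.

Compound list
1 | (S)-benzyl glycidyl ether | C1O[C@@H]1COCc1ccccc1 | starting material
2 | triethyl phosphonoacetate | CCOC(=O)CP(=O)(OCC)OCC | starting material
3 | ethyl (4S)-5-(benzyloxy)-2-(diethoxyphosphoryl)-4-hydroxypentanoate (sodium alkoxide in the flask) | CCOC(=O)C(C[C@H](O)COCc1ccccc1)P(=O)(OCC)OCC | intermediate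
4 | diethyl [(5S)-5-[(benzyloxy)methyl]-2-oxooxolan-3-yl]phosphonate | CCOP(=O)(OCC)C1C[C@@H](COCc2ccccc2)OC1=O | intermediate
5 | 3-[(4-methoxybenzyl)oxy]propanal | O=CCCOCc1ccc(OC)cc1 | starting material
6 | (3E,5S)-5-[(benzyloxy)methyl]-3-{3-[(4-methoxybenzyl)oxy]propylidene}oxolan-2-one | O=C1/C(=C/CCOCc2ccc(OC)cc2)C[C@@H](COCc2ccccc2)O1 | intermediate
7 | (2E,4S)-5-(benzyloxy)-2-{3-[(4-methoxybenzyl)oxy]propylidene}pentane-1,4-diol | OC/C(=C/CCOCc1ccc(OC)cc1)C[C@H](O)COCc1ccccc1 | intermediate
8 | (2S)-1-(benzyloxy)-3-[(2R,3R)-2-(hydroxymethyl)-3-{2-[(4-methoxybenzyl)oxy]ethyl}oxiran-2-yl]propan-2-ol | COc1ccc(COCC[C@H]2O[C@@]2(CO)C[C@H](O)COCc2ccccc2)cc1 | intermediate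
9 | bis-TBS ether of 8 | COc1ccc(COCC[C@H]2O[C@@]2(CO[Si](C)(C)C(C)(C)C)C[C@H](O[Si](C)(C)C(C)(C)C)COCc2ccccc2)cc1 | intermediate
10 | 2-[(2R,3R)-3-[(2S)-3-(benzyloxy)-2-(TBSO)propyl]-3-[(TBSO)methyl]oxiran-2-yl]ethan-1-ol | OCC[C@H]1O[C@@]1(CO[Si](C)(C)C(C)(C)C)C[C@H](O[Si](C)(C)C(C)(C)C)COCc1ccccc1 | intermediate
11 | (2R,3R)-2-[(2S)-3-(benzyloxy)-2-(TBSO)propyl]-3-(2-iodoethyl)-2-[(TBSO)methyl]oxirane | ICC[C@H]1O[C@@]1(CO[Si](C)(C)C(C)(C)C)C[C@H](O[Si](C)(C)C(C)(C)C)COCc1ccccc1 | intermediate
12 | diethyl {2-[methoxy(methyl)amino]-2-oxoethyl}phosphonate | CCOP(=O)(OCC)CC(=O)N(C)OC | starting material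
13 | diethyl [(2RS)-4-{(2R,3R)-3-[(2S)-3-(benzyloxy)-2-(TBSO)propyl]-3-[(TBSO)methyl]oxiran-2-yl}-1-[methoxy(methyl)amino]-1-oxobutan-2-yl]phosphonate | CCOP(=O)(OCC)C(CC[C@H]1O[C@@]1(CO[Si](C)(C)C(C)(C)C)C[C@H](O[Si](C)(C)C(C)(C)C)COCc1ccccc1)C(=O)N(C)OC | intermediate
14 | as 13 with (2S)-3-hydroxy-2-(TBSO)propyl in place of the benzyloxy side chain (C7–OH) | CCOP(=O)(OCC)C(CC[C@H]1O[C@@]1(CO[Si](C)(C)C(C)(C)C)C[C@H](O[Si](C)(C)C(C)(C)C)CO)C(=O)N(C)OC | intermediate
15 | as 13 with (2S)-3-oxo-2-(TBSO)propyl side chain (C7 aldehyde) | CCOP(=O)(OCC)C(CC[C@H]1O[C@@]1(CO[Si](C)(C)C(C)(C)C)C[C@H](O[Si](C)(C)C(C)(C)C)C=O)C(=O)N(C)OC | intermediate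
16 | (triphenylphosphoranylidene)acetaldehyde | O=CC=P(c1ccccc1)(c1ccccc1)c1ccccc1 | starting material
17 | as 13 with (2S,3E)-5-oxo-2-(TBSO)pent-3-en-1-yl side chain (E-enal) | CCOP(=O)(OCC)C(CC[C@H]1O[C@@]1(CO[Si](C)(C)C(C)(C)C)C[C@H](O[Si](C)(C)C(C)(C)C)/C=C/C=O)C(=O)N(C)OC | intermediate
18 | (1R,8S,10R)-1,10-epoxy-8-(TBSO)-10-[(TBSO)methyl]cyclodeca-4E,6E-diene with C(=O)N(OMe)Me on C4 | CON(C)C(=O)/C1=C/C=C/[C@@H](O[Si](C)(C)C(C)(C)C)C[C@]2(CO[Si](C)(C)C(C)(C)C)O[C@@H]2CC1 | intermediate
19 | (1R,8S,10R)-1,10-epoxy-8-(TBSO)-10-[(TBSO)methyl]cyclodeca-4E,6E-diene-4-carbaldehyde | O=C/C1=C/C=C/[C@@H](O[Si](C)(C)C(C)(C)C)C[C@]2(CO[Si](C)(C)C(C)(C)C)O[C@@H]2CC1 | intermediate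
20 | 2-bromoacrylic acid | C=C(Br)C(=O)O | starting material
21 | C6-palladated six-membered carboxylate palladacycle (σ-allyl form, ligands omitted) | C=C1C(=O)O[Pd][C@@H]2/C=C(/C=O)CC[C@H]3O[C@@]3(CO[Si](C)(C)C(C)(C)C)C[C@H](O[Si](C)(C)C(C)(C)C)[C@@H]12 | intermediate
22 | (1R,6R,7S,8S,10R,4E)-8,14-bis(TBSO)-1,10-epoxy-15-oxogermacra-4,11(13)-dien-12,6-olide (geometry at C7 as in the target; the descriptor changes with the silyl group on O8) | C=C1C(=O)O[C@@H]2/C=C(/C=O)CC[C@H]3O[C@@]3(CO[Si](C)(C)C(C)(C)C)C[C@H](O[Si](C)(C)C(C)(C)C)[C@@H]12 | intermediate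
23 | (1R,6R,7R,8S,10R,4E)-1,10-epoxy-8,14-dihydroxy-15-oxogermacra-4,11(13)-dien-12,6-olide | C=C1C(=O)O[C@@H]2/C=C(/C=O)CC[C@H]3O[C@@]3(CO)C[C@H](O)[C@@H]12 | intermediate
24 | CNP0211286.1, (1R,6R,7R,8S,10R,4E)-8,14-diacetoxy-1,10-epoxy-15-oxogermacra-4,11(13)-dien-12,6-olide | C=C1C(=O)O[C@@H]2/C=C(/C=O)CC[C@H]3O[C@@]3(COC(C)=O)C[C@H](OC(C)=O)[C@@H]12 | target

Total step count: 16. Longest linear sequence: 16 steps (from 1).

Steps most likely to fail

Step 14. After carbopalladation the palladium sits on an aldehyde-stabilised allyl (O-bound dienolate) that may undergo β-hydride elimination or protonation faster than C–O bond formation, and the electron-poor diene may insert sluggishly. The fallback sets out from 19 and returns at 22 by removing the acceptor before the annulation. Luche reduction of 19 (NaBH4, CeCl3·7H2O, MeOH, −40 °C) should give the ten-membered dienol F1. Heteroannulation of this ordinary electron-rich 1,3-diene with 20 under the same palladium catalysis would run through a classical η3-allyl intermediate and give the hydroxymethyl lactone F2. Allylic oxidation of F2 with MnO2 in CH2Cl2 then leads back to 22.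

Step 12. The hindered α-branched phosphonate carbanion may close the strained ten-membered ring too slowly, so that intermolecular olefination (oligomers) or γ-deprotonation of the enal takes over. The fallback sets out from 15 and returns at 18, closing the ring at C5–C6 by a Heck reaction instead. Takai olefination of 15 (CrCl2, CHI3, THF, 0 °C) should give the E-vinyl iodide F3. Horner–Wadsworth–Emmons methylenation of F3 (NaH, paraformaldehyde, THF) would give the 2-substituted N-methoxy-N-methylacrylamide F4. An intramolecular endo Heck cyclisation of F4 (Pd(OAc)2, P(o-tol)3, K2CO3, n-Bu4NCl, DMF, 70 °C, high dilution), with β-hydride elimination towards C5, would then form the conjugated diene of 18.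

Step 15. Once the silyl groups are off, the free C8 hydroxyl can attack the lactone carbonyl (translactonisation from O6 to O8), and fluoride or HF can open the epoxide or add to the α-methylene lactone. The fallback sets out from 19 and returns at 24 by exchanging the protecting groups before the lactone exists. HF·pyridine on 19 should give the dienal diol F5, and Ac2O/pyridine the dienal bis-acetate F6. The palladium-catalysed annulation of F6 with 20 would then give 24 directly.

Further compounds
F1 | step 14 | (1R,8S,10R)-1,10-epoxy-4-(hydroxymethyl)-8-(TBSO)-10-[(TBSO)methyl]cyclodeca-4E,6E-diene | OC/C1=C/C=C/[C@@H](O[Si](C)(C)C(C)(C)C)C[C@]2(CO[Si](C)(C)C(C)(C)C)O[C@@H]2CC1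
F2 | step 14 | 22 with CH2OH in place of the C15 aldehyde | C=C1C(=O)O[C@@H]2/C=C(/CO)CC[C@H]3O[C@@]3(CO[Si](C)(C)C(C)(C)C)C[C@H](O[Si](C)(C)C(C)(C)C)[C@@H]12
F3 | step 12 | E-vinyl iodide from 15 (CH=CHI in place of CHO) | CCOP(=O)(OCC)C(CC[C@H]1O[C@@]1(CO[Si](C)(C)C(C)(C)C)C[C@H](O[Si](C)(C)C(C)(C)C)/C=C/I)C(=O)N(C)OC
F4 | step 12 | 2-substituted N-methoxy-N-methylacrylamide bearing the E-vinyl iodide | C=C(CC[C@H]1O[C@@]1(CO[Si](C)(C)C(C)(C)C)C[C@H](O[Si](C)(C)C(C)(C)C)/C=C/I)C(=O)N(C)OC
F5 | step 15 | (1R,8S,10R)-1,10-epoxy-8-hydroxy-10-(hydroxymethyl)cyclodeca-4E,6E-diene-4-carbaldehyde | O=C/C1=C/C=C/[C@@H](O)C[C@]2(CO)O[C@@H]2CC1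
F6 | step 15 | bis-acetate of F5 | O=C/C1=C/C=C/[C@@H](OC(C)=O)C[C@]2(COC(C)=O)O[C@@H]2CC1
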